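- 29.8 % of the substrate charged is the mean of the south-east readings, so I ask what holds that flask flat with about 70.2 % of the substrate unreacted, if what reacted stands as product.

| flask | substrate | reagent | initiator | remark | time |
|---|---|---|---|---|---|
| south-east | 0.10 M | 2 equiv | 1 mol% | the very flask that is asked about, followed so far |  |
| east | 0.050 M | 2 equiv | 1 mol% | run made earlier |  |
| flask | 0.10 M | 2.00 equiv | 1 mol% |  | 6.0 h |

| run | time / min | product / % |
|---|---|---|
| south-east | 25.0 | 29.2 |
| south-east | 40.0 | 29.6 |
| south-east | 80.0 | 30.9 |
| south-east | 150 | 29.5 |
| south-east | 300 | 29.8 |
| east | 2.50 | 7.7 |
| east | 5.00 | 12.0 |
| east | 10.0 | 18.4 |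
| east | 15.0 | 22.1 |
| east | 30.0 | 22.8 |

(readings scatter by 1 percentage point)

- product, in percent of the substrate first charged, at 6.0 h
- what to do for the largest gain in product; "none" if nothing gains more than 2 percentage points (dawn / dusk / spring / winter / none)
- product present, with what was taken out counted in, in percent of the substrate first charged, after dusk
- product present, with what was taken out counted in, in percent of the substrate first charged, after winter

- dawn: at 6.0 h add substrate, 50.0 % of the amount charged, then wait 6.0 h
- dusk: change nothing and wait 6.0 h more
- spring: at 6.0 h add reagent, 100 % of the amount charged, then wait 6.0 h
- winter: at 6.0 h take out 90 % of the product then present, then wait 6.0 h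

- product taken out counts as made
- the analysis behind the earlier runs scatters by 1 percentage point, standard deviation
- additions bring no volume worth counting

- The fastest rung of my ladder is the rise of the east flask: measured against its last reading, its reading at 10.0 min gives a time constant of 6.08 min.
- The next rung is the first south-east reading at 25.0 min, which is later than that time constant, so if both flasks share it, the south-east flask is already flat there, as its readings show.
- The slowest rung is the look at 6.0 h, about 59.2 time constants in, so I expect the south-east flask to stand unchanged.
- The end state looks like a progress curve whose driver dies while substrate still stands, which is dead-end kinetics. Suppose the substrate falls first order under a driver, which I take to be the initiator, that decays away: then its logarithm falls by a finite total.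
- For the south-east flask that total is 0.354, and I call it the burn-out reach, the natural logarithm of substrate charged over substrate left once the flask is flat.
- If the rate goes as the root of the initiator, and the loading is held in mol%, the reach grows as the root of the concentration.
- On the east flask this rule gives 22.1 %. The last reading there is 22.8 %, a gap of 0.67 percentage points, smaller than the scatter of 1 point.
- So I commit to 29.8 % now and to no useful option, because on this reckoning the driver has decayed long before the options begin.
- The forecast agrees: 29.8 % now, none as best, 29.8 % after dusk and 29.8 % after winter, on the ground that “the chain stops because the initiator is spent”.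
- The flask gives 29.8 %, and the best choice is none: dawn gains 0.006 points, dusk 0 points, spring 0 points and winter 0 points, leaving 29.8 % after dusk and 29.8 % after winter. Its reach is 0.354. Neither the loss of reagent to the dormant form nor the backward step makes a difference worth counting to the product at 6.0 h.

    initiator → 2 initiating radical (k = 0.331 min⁻¹)
    substrate + initiating radical → chain carrier (k = 2.64 × 10⁵ L mol⁻¹ min⁻¹)
    reagent + chain carrier ⇌ product + initiating radical (K = 0.151, k = 2.09 × 10⁵ L mol⁻¹ s⁻¹)
    2 initiating radical → ended chains A (k = 1.10 × 10⁸ L mol⁻¹ s⁻¹)
    2 chain carrier → ended chains B (k = 1.20 × 10⁶ L mol⁻¹ s⁻¹)
    reagent ⇌ dormant form (K = 1.10, k = 0.212 min⁻¹)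

- The neighbouring flask holds 0.060 M of substrate, with the same equivalents, loading and time. The reach scaled by the root of the concentration ratio becomes 0.274, which reckons to 24.0 % product. That flask has 0 % of its initiator and 76 % of its substrate left, and its product stands at 24.1 %.

The earlier runs and the new flask are calculated with constants of no real substance; scatter was added.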